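**Retrosynthetic overview** (target numbered as 12-oxabicyclo[9.1.0]dodecane: C1 = methyl-bearing oxirane carbon, C2 = ester carbinol, C3=C4, C5 = quaternary carbon, C7=C8 with CH2OH on C8, C9, C10, C11 = oxirane CH, O12)
1. End game: 4-methoxybenzyl ether cleavage ⇐ esterification of C2–OH with 3-methylbut-2-enoic acid ⇐ hydroxyl-directed epoxidation of the (Z)-C1=C11 olefin of an eleven-membered trienol.
2. Key disconnection C9–C10 (ring closure). Enabling feature: C10 is attached to oxirane carbon C11, so it is allylic once the C1–C11 oxirane is taken back to the (Z)-C1=C11 olefin and can carry a phenylsulfonyl-stabilised carbanion; C9 is attached to C8 of the C7=C8–CH2OH unit, so it is the β-carbon of an α-substituted acrylate when CH2OH is CO2CH3 and C7 bears acetate (Morita–Baylis–Hillman acetate). An intramolecular SN2′ alkylation then closes the eleven-membered carbocycle and creates the (7E) olefin in one operation.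
3. Open-chain precursor: C5 and the (3E) olefin by Johnson–Claisen chirality transfer from a CBS-derived (R)-allylic alcohol; C2 by zinc/ProPhenol alkynylation of the derived enal; the (Z)-C1=C11 olefin by syn-methylcupration of the ynoate; sulfone and Baylis–Hillman acetate installed at the two chain ends.
4. Order of ring formation: eleven-membered carbocycle first (step 16), oxirane second (step 21).

Key step: step 16

Assumption: the catalyst antipodes named in steps 4 and 8 are those expected from the usual CBS and ProPhenol facial models to give (2R)-9 and (4S)-15; if the sense is opposite on these substrates the mirror-image catalyst is used.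

**Step 1**
Reactants: 1 5-bromo-2-methylpent-2-ene; 2 lithium acetylide–ethylenediamine complex (LiC≡CH·H2NCH2CH2NH2)
Product: 3 6-methylhept-5-en-1-yne
Conditions: DMSO, 10 °C → rt
Reagents that add atoms: none
Why: SN2 alkylation of the acetylide by an unhindered primary bromide in a dipolar aprotic solvent, with no stereocentre formed.

**Step 2**
Reactants: 3 6-methylhept-5-en-1-yne; 4 2-[(tert-butyldimethylsilyl)oxy]acetaldehyde
Product: 7 rac-(3E)-1-[(tert-butyldimethylsilyl)oxy]-4,8-dimethylnona-3,7-dien-2-ol, via alkenyldimethylalane 5 (not isolated), via lithium alkenylaluminate 6 (not isolated)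
Conditions: Al(CH3)3, (C5H5)2ZrCl2 (cat.), CH2Cl2, 0 °C → rt; volatiles removed; n-C4H9Li, hexane/THF, −78 → 0 °C; then 4, −78 °C → rt; aq. KNaC4H4O6
Reagents that add atoms: trimethylaluminium C[Al](C)C; n-butyllithium [Li]CCCC (retained only in intermediate 6)
Why: Zirconium-catalysed syn-carboalumination (Negishi carboalumination) puts CH3 on the internal and aluminium on the terminal alkyne carbon, which fixes the (E)-trisubstituted olefin, and the derived alkenylaluminate transfers the alkenyl group to the aldehyde with retention of geometry, the carbinol centre being racemic and reset in step 4.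

**Step 3**
Reactants: 7 rac-(3E)-1-[(tert-butyldimethylsilyl)oxy]-4,8-dimethylnona-3,7-dien-2-ol
Product: 8 (3E)-1-[(tert-butyldimethylsilyl)oxy]-4,8-dimethylnona-3,7-dien-2-one
Conditions: Dess–Martin periodinane, NaHCO3, CH2Cl2, 0 °C → rt
Reagents that add atoms: none
Why: Buffered Dess–Martin oxidation of a secondary allylic alcohol should give the enone without olefin isomerisation and erases the racemic centre.

**Step 4**
Reactants: 8 (3E)-1-[(tert-butyldimethylsilyl)oxy]-4,8-dimethylnona-3,7-dien-2-one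
Product: 9 (2R,3E)-1-[(tert-butyldimethylsilyl)oxy]-4,8-dimethylnona-3,7-dien-2-ol
Conditions: (R)-2-methyl-CBS-oxazaborolidine (10 mol %), BH3·S(CH3)2, THF, −30 °C; MeOH
Reagents that add atoms: none
Why: Corey–Bakshi–Shibata reduction, in which the oxazaborolidine–borane complex binds the carbonyl with the alkenyl group as the large substituent and delivers hydride to one face, so the (R)-catalyst should set the (2R) carbinol.

**Step 5**
Reactants: 9 (2R,3E)-1-[(tert-butyldimethylsilyl)oxy]-4,8-dimethylnona-3,7-dien-2-ol; 10 triethyl orthoacetate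
Product: 11 ethyl (3S,4E)-6-[(tert-butyldimethylsilyl)oxy]-3-methyl-3-(4-methylpent-3-en-1-yl)hex-4-enoate
Conditions: EtCO2H (cat.), neat in 10, 140 °C, EtOH distilled off
Reagents that add atoms: none
Why: Johnson–Claisen rearrangement through a chair transition state with the CH2OSi group pseudo-equatorial delivers the new C–C bond suprafacially, so the (R) carbinol and the (E)-trisubstituted olefin are translated into the (S) quaternary carbon (1,3-chirality transfer) and the new disubstituted olefin is formed E.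

**Step 6**
Reactants: 11 ethyl (3S,4E)-6-[(tert-butyldimethylsilyl)oxy]-3-methyl-3-(4-methylpent-3-en-1-yl)hex-4-enoate
Product: 12 ethyl (3S,4E)-6-hydroxy-3-methyl-3-(4-methylpent-3-en-1-yl)hex-4-enoate
Conditions: Bu4NF, THF, 0 °C → rt
Reagents that add atoms: none
Why: Fluoride cleavage of a primary silyl ether, to which the ester and the olefins are inert.

**Step 7**
Reactants: 12 ethyl (3S,4E)-6-hydroxy-3-methyl-3-(4-methylpent-3-en-1-yl)hex-4-enoate
Product: 13 ethyl (3S,4E)-3-methyl-3-(4-methylpent-3-en-1-yl)-6-oxohex-4-enoate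
Conditions: MnO2, CH2Cl2, rt
Reagents that add atoms: none
Why: Chemoselective MnO2 oxidation of a primary allylic alcohol should give the (E)-enal without touching the ester or the quaternary centre.

**Step 8**
Reactants: 13 ethyl (3S,4E)-3-methyl-3-(4-methylpent-3-en-1-yl)-6-oxohex-4-enoate; 14 methyl propiolate
Product: 15 9-ethyl 1-methyl (4S,5E,7S)-4-hydroxy-7-methyl-7-(4-methylpent-3-en-1-yl)non-5-en-2-ynedioate
Conditions: Zn(CH3)2, (R,R)-ProPhenol (20 mol %), Ph3P=O (40 mol %), toluene, 0–4 °C; sat. aq. NH4Cl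
Reagents that add atoms: none
Why: Zinc/ProPhenol-catalysed enantioselective alkynylation, in which the dinuclear zinc complex holds the zinc acetylide of 14 and the enal and directs 1,2-addition to the Re face, sets the (4S) carbinol under catalyst control, the remote quaternary centre exerting no bias.

**Step 9**
Reactants: 15 9-ethyl 1-methyl (4S,5E,7S)-4-hydroxy-7-methyl-7-(4-methylpent-3-en-1-yl)non-5-en-2-ynedioate
Product: 16 9-ethyl 1-methyl (4S,5E,7S)-4-[(tert-butyldimethylsilyl)oxy]-7-methyl-7-(4-methylpent-3-en-1-yl)non-5-en-2-ynedioate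
Conditions: tert-butyldimethylsilyl triflate, 2,6-lutidine, CH2Cl2, −78 °C
Reagents that add atoms: tert-butyldimethylsilyl trifluoromethanesulfonate CC(C)(C)[Si](C)(C)OS(=O)(=O)C(F)(F)F
Why: Silylation with the silyl triflate and a hindered, non-nucleophilic pyridine base protects the carbinol without conjugate addition of a base to the ynoate.

**Step 10**
Reactants: 16 9-ethyl 1-methyl (4S,5E,7S)-4-[(tert-butyldimethylsilyl)oxy]-7-methyl-7-(4-methylpent-3-en-1-yl)non-5-en-2-ynedioate
Product: 17 9-ethyl 1-methyl (2Z,4S,5E,7S)-4-[(tert-butyldimethylsilyl)oxy]-3,7-dimethyl-7-(4-methylpent-3-en-1-yl)nona-2,5-dienedioate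
Conditions: CH3Li, CuI, THF, −78 °C; MeOH, −78 °C; then aq. NH4Cl
Reagents that add atoms: lithium dimethylcuprate (from CH3Li and CuI) [Li+].C[Cu-]C
Why: Syn-carbocupration of the ynoate by the Gilman reagent with cold protonation places CH3 and H cis, so the carbinol carbon and the ester end up cis in the (2Z)-trisubstituted enoate, while the silyl ether prevents lactonisation and the saturated ethyl ester is inert at −78 °C.

**Step 11**
Reactants: 17 9-ethyl 1-methyl (2Z,4S,5E,7S)-4-[(tert-butyldimethylsilyl)oxy]-3,7-dimethyl-7-(4-methylpent-3-en-1-yl)nona-2,5-dienedioate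
Product: 18 (2Z,4S,5E,7S)-4-[(tert-butyldimethylsilyl)oxy]-3,7-dimethyl-7-(4-methylpent-3-en-1-yl)nona-2,5-diene-1,9-diol
Conditions: (i-C4H9)2AlH (6 equiv), CH2Cl2, −78 → 0 °C; aq. KNaC4H4O6
Reagents that add atoms: none
Why: Exhaustive hydride reduction by diisobutylaluminium hydride converts the (Z)-enoate (1,2-reduction) and the saturated ester into primary alcohols without changing either olefin geometry.

**Step 12**
Reactants: 18 (2Z,4S,5E,7S)-4-[(tert-butyldimethylsilyl)oxy]-3,7-dimethyl-7-(4-methylpent-3-en-1-yl)nona-2,5-diene-1,9-diol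
Product: 20 (3S,4E,6S,7Z)-6-[(tert-butyldimethylsilyl)oxy]-3,7-dimethyl-3-(4-methylpent-3-en-1-yl)-9-(phenylsulfonyl)nona-4,7-dien-1-ol, via allylic bromide 19 (not isolated)
Conditions: N-bromosuccinimide, (CH3)2S, CH2Cl2, −20 → 0 °C; then PhSO2Na, DMF, rt
Reagents that add atoms: N-bromosuccinimide O=C1CCC(=O)N1Br; sodium benzenesulfinate [Na+].[O-]S(=O)c1ccccc1
Why: Corey–Kim bromination converts only the allylic hydroxyl (the saturated alkoxysulfonium salt returns the alcohol on work-up), and SN2 displacement by sulfinate through sulfur should give the primary allylic sulfone with the (Z) geometry retained.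

**Step 13**
Reactants: 20 (3S,4E,6S,7Z)-6-[(tert-butyldimethylsilyl)oxy]-3,7-dimethyl-3-(4-methylpent-3-en-1-yl)-9-(phenylsulfonyl)nona-4,7-dien-1-ol
Product: 21 (3S,4E,6S,7Z)-6-[(tert-butyldimethylsilyl)oxy]-3,7-dimethyl-3-(4-methylpent-3-en-1-yl)-9-(phenylsulfonyl)nona-4,7-dienal
Conditions: Dess–Martin periodinane, NaHCO3, CH2Cl2, 0 °C → rt
Reagents that add atoms: none
Why: Dess–Martin oxidation of the remaining primary alcohol gives the aldehyde, which has no epimerisable centre, and leaves the sulfone and the silyl ether untouched.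

**Step 14**
Reactants: 21 (3S,4E,6S,7Z)-6-[(tert-butyldimethylsilyl)oxy]-3,7-dimethyl-3-(4-methylpent-3-en-1-yl)-9-(phenylsulfonyl)nona-4,7-dienal; 22 methyl acrylate
Product: 23 methyl (5S,6E,8S,9Z)-8-[(tert-butyldimethylsilyl)oxy]-3-hydroxy-5,9-dimethyl-2-methylidene-5-(4-methylpent-3-en-1-yl)-11-(phenylsulfonyl)undeca-6,9-dienoate (both C3 epimers)
Conditions: DABCO (1 equiv), MeOH (cat.), neat in 22, rt, several days
Reagents that add atoms: none
Why: Morita–Baylis–Hillman reaction, in which the amine adds to the acrylate and the zwitterionic enolate adds to the α-unbranched aldehyde, the new carbinol centre being formed as a mixture that is removed in step 16.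

**Step 15**
Reactants: 23 methyl (5S,6E,8S,9Z)-8-[(tert-butyldimethylsilyl)oxy]-3-hydroxy-5,9-dimethyl-2-methylidene-5-(4-methylpent-3-en-1-yl)-11-(phenylsulfonyl)undeca-6,9-dienoate (both C3 epimers)
Product: 24 methyl (5S,6E,8S,9Z)-3-acetoxy-8-[(tert-butyldimethylsilyl)oxy]-5,9-dimethyl-2-methylidene-5-(4-methylpent-3-en-1-yl)-11-(phenylsulfonyl)undeca-6,9-dienoate (both C3 epimers)
Conditions: Ac2O, pyridine, DMAP (cat.), CH2Cl2, 0 °C → rt
Reagents that add atoms: acetic anhydride CC(=O)OC(C)=O
Why: Acetylation of the secondary allylic alcohol turns it into the leaving group for the addition–elimination of step 16.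

**Step 16**
Reactants: 24 methyl (5S,6E,8S,9Z)-3-acetoxy-8-[(tert-butyldimethylsilyl)oxy]-5,9-dimethyl-2-methylidene-5-(4-methylpent-3-en-1-yl)-11-(phenylsulfonyl)undeca-6,9-dienoate (both C3 epimers)
Product: 25 methyl (1E,4S,5E,7S,8Z)-7-[(tert-butyldimethylsilyl)oxy]-4,8-dimethyl-4-(4-methylpent-3-en-1-yl)-10-(phenylsulfonyl)cycloundeca-1,5,8-triene-1-carboxylate (both C10 epimers)
Conditions: KN(Si(CH3)3)2 (1.1 equiv), THF, −78 → −20 °C, syringe-pump addition of 24 (final ca. 1 mM); sat. aq. NH4Cl at −78 °C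
Reagents that add atoms: none
Why: Proposed new method: KN(Si(CH3)3)2 removes a proton from the allylic sulfone CH2 (the only carbon acid near pKa 22 in 24), the α-sulfonyl allyl carbanion adds through its α-carbon to the unsubstituted acrylate terminus (intramolecular Michael addition) and the resulting ester enolate expels the β-acetate (E1cB), an overall intramolecular SN2′ alkylation that forms the bond between the sulfone carbon and the former acrylate CH2 (C9–C10 of the target numbering), closes the eleven-membered carbocycle and creates the trisubstituted enoate in one operation. The closest known reaction types are the intermolecular SN2′ (addition–elimination) alkylation of stabilised carbanions by Morita–Baylis–Hillman acetates and the ring closure of sulfone-stabilised allyl carbanions onto allylic halides established for ten-, eleven- and fourteen-membered 1,5-diene terpenoid carbocycles; their combination in a macrocyclisation is what is new. The ring closes in the 11-endo-trig mode with respect to the acrylate C=C, both acrylate carbons ending up in the ring. The only new stereocentre is the sulfone-bearing carbon, which is not controlled and is erased in step 18, and both acetate epimers of 24 converge on the same enoate. The enoate geometry is set in the elimination, where the ester prefers to lie trans to the ring CH2 on the β-carbon (tiglate-type, the usual outcome with Baylis–Hillman esters), which is also the ring-cis arrangement required. The step needs α- over γ-attack of the allyl anion (γ-attack would build a quaternary carbon inside a nine-membered ring), retention of the Z geometry (the sulfonyl allyl anion is configurationally stable at low temperature) and ring closure over oligomerisation, which slow addition to high dilution and the pre-folding of the chain by the quaternary carbon, the E olefin and the Z olefin should secure.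

**Step 17**
Reactants: 25 methyl (1E,4S,5E,7S,8Z)-7-[(tert-butyldimethylsilyl)oxy]-4,8-dimethyl-4-(4-methylpent-3-en-1-yl)-10-(phenylsulfonyl)cycloundeca-1,5,8-triene-1-carboxylate (both C10 epimers)
Product: 26 [(1E,4S,5E,7S,8Z)-7-[(tert-butyldimethylsilyl)oxy]-4,8-dimethyl-4-(4-methylpent-3-en-1-yl)-10-(phenylsulfonyl)cycloundeca-1,5,8-trien-1-yl]methanol (both C10 epimers)
Conditions: (i-C4H9)2AlH (3 equiv), CH2Cl2, −78 °C; aq. KNaC4H4O6
Reagents that add atoms: none
Why: 1,2-Reduction of the conjugated methyl ester by diisobutylaluminium hydride at low temperature should give the allylic alcohol without affecting the sulfone, the silyl ether or the olefin geometry.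

**Step 18**
Reactants: 26 [(1E,4S,5E,7S,8Z)-7-[(tert-butyldimethylsilyl)oxy]-4,8-dimethyl-4-(4-methylpent-3-en-1-yl)-10-(phenylsulfonyl)cycloundeca-1,5,8-trien-1-yl]methanol (both C10 epimers)
Product: 27 [(1E,4S,5E,7S,8Z)-7-[(tert-butyldimethylsilyl)oxy]-4,8-dimethyl-4-(4-methylpent-3-en-1-yl)cycloundeca-1,5,8-trien-1-yl]methanol
Conditions: PdCl2(dppp) (10 mol %), LiBH(C2H5)3 (4 equiv), THF, 0 °C → rt
Reagents that add atoms: none
Why: Palladium-catalysed reductive desulfonylation of an allylic sulfone, in which zerovalent palladium ionises the allylic C–S bond and hydride is delivered to the less substituted allyl terminus (the former sulfone carbon), so the olefin stays in place and, because the fully substituted terminus cannot isomerise through a sigma-bound palladium, should keep its Z geometry while the sulfone stereocentre disappears.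

**Step 19**
Reactants: 27 [(1E,4S,5E,7S,8Z)-7-[(tert-butyldimethylsilyl)oxy]-4,8-dimethyl-4-(4-methylpent-3-en-1-yl)cycloundeca-1,5,8-trien-1-yl]methanol
Product: 28 tert-butyl{[(1S,2Z,6E,9S,10E)-6-{[(4-methoxybenzyl)oxy]methyl}-2,9-dimethyl-9-(4-methylpent-3-en-1-yl)cycloundeca-2,6,10-trien-1-yl]oxy}dimethylsilane
Conditions: NaH, 4-methoxybenzyl chloride, Bu4NI (cat.), THF/DMF, 0 °C → rt
Reagents that add atoms: 4-methoxybenzyl chloride COc1ccc(CCl)cc1
Why: Williamson etherification of the primary allylic alkoxide, now free of acidic sulfone protons, protects the hydroxymethyl group orthogonally to the secondary silyl ether.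

**Step 20**
Reactants: 28 tert-butyl{[(1S,2Z,6E,9S,10E)-6-{[(4-methoxybenzyl)oxy]methyl}-2,9-dimethyl-9-(4-methylpent-3-en-1-yl)cycloundeca-2,6,10-trien-1-yl]oxy}dimethylsilane
Product: 29 (1S,2Z,6E,9S,10E)-6-{[(4-methoxybenzyl)oxy]methyl}-2,9-dimethyl-9-(4-methylpent-3-en-1-yl)cycloundeca-2,6,10-trien-1-ol
Conditions: Bu4NF, THF, rt → 40 °C
Reagents that add atoms: none
Why: Fluoride cleavage of the secondary silyl ether under non-acidic conditions unmasks the doubly allylic alcohol that directs the epoxidation, the benzyl-type ether being stable.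

**Step 21**
Reactants: 29 (1S,2Z,6E,9S,10E)-6-{[(4-methoxybenzyl)oxy]methyl}-2,9-dimethyl-9-(4-methylpent-3-en-1-yl)cycloundeca-2,6,10-trien-1-ol
Product: 30 (1S,2S,3E,5S,7E,11R)-8-{[(4-methoxybenzyl)oxy]methyl}-1,5-dimethyl-5-(4-methylpent-3-en-1-yl)-12-oxabicyclo[9.1.0]dodeca-3,7-dien-2-ol
Conditions: VO(acac)2 (5 mol %), t-BuOOH, CH2Cl2, 0 °C → rt
Reagents that add atoms: tert-butyl hydroperoxide CC(C)(C)OO
Why: Hydroxyl-directed epoxidation by the vanadium alkoxide–peroxide complex touches only olefins allylic to the free hydroxyl and should prefer the more nucleophilic trisubstituted (Z)-olefin, delivering oxygen to the face syn to the hydroxyl in the conformer whose ring bond from the carbinol carbon lies roughly perpendicular to the olefin on the opposite face, which gives the cis (erythro) epoxy alcohol and so sets both oxirane stereocentres.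

**Step 22**
Reactants: 30 (1S,2S,3E,5S,7E,11R)-8-{[(4-methoxybenzyl)oxy]methyl}-1,5-dimethyl-5-(4-methylpent-3-en-1-yl)-12-oxabicyclo[9.1.0]dodeca-3,7-dien-2-ol; 31 3-methylbut-2-enoic acid
Product: 32 (1R,2S,3E,5S,7E,11R)-8-{[(4-methoxybenzyl)oxy]methyl}-1,5-dimethyl-5-(4-methylpent-3-en-1-yl)-12-oxabicyclo[9.1.0]dodeca-3,7-dien-2-yl 3-methylbut-2-enoate
Conditions: DCC, DMAP, CH2Cl2, 0 °C → rt
Reagents that add atoms: none
Why: Steglich esterification of the hindered epoxy alcohol with the free conjugated acid avoids the vinylketene pathway that deconjugates the acid chloride and touches no stereocentre (the C1 descriptor changes only because of the CIP rules).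

**Step 23**
Reactants: 32 (1R,2S,3E,5S,7E,11R)-8-{[(4-methoxybenzyl)oxy]methyl}-1,5-dimethyl-5-(4-methylpent-3-en-1-yl)-12-oxabicyclo[9.1.0]dodeca-3,7-dien-2-yl 3-methylbut-2-enoate
Product: 33 (1R,2S,3E,5S,7E,11R)-8-(hydroxymethyl)-1,5-dimethyl-5-(4-methylpent-3-en-1-yl)-12-oxabicyclo[9.1.0]dodeca-3,7-dien-2-yl 3-methylbut-2-enoate
Conditions: DDQ (1.3 equiv), CH2Cl2/pH 7 phosphate buffer, 0 °C
Reagents that add atoms: none
Why: Oxidative cleavage of the 4-methoxybenzyl ether by DDQ (benzylic hydride abstraction, then hydrolysis of the oxocarbenium ion) under buffered conditions should leave the oxirane, the ester and the olefins intact.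

**Compound list**
1 | 5-bromo-2-methylpent-2-ene | CC(C)=CCCBr | starting material
2 | lithium acetylide–ethylenediamine complex | [Li+].[C-]#C.NCCN | starting material
3 | 6-methylhept-5-en-1-yne | CC(C)=CCCC#C | intermediate
4 | 2-[(tert-butyldimethylsilyl)oxy]acetaldehyde | O=CCO[Si](C)(C)C(C)(C)C | starting material
5 | [(1E)-2,6-dimethylhepta-1,5-dien-1-yl]dimethylaluminium | CC(C)=CCC/C(C)=C/[Al](C)C | intermediate
6 | lithium butyl[(1E)-2,6-dimethylhepta-1,5-dien-1-yl]dimethylaluminate | CC(C)=CCC/C(C)=C/[Al-](C)(C)CCCC.[Li+] | intermediate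
7 | rac-(3E)-1-[(tert-butyldimethylsilyl)oxy]-4,8-dimethylnona-3,7-dien-2-ol | CC(C)=CCC/C(C)=C/C(O)CO[Si](C)(C)C(C)(C)C | intermediate
8 | (3E)-1-[(tert-butyldimethylsilyl)oxy]-4,8-dimethylnona-3,7-dien-2-one | CC(C)=CCC/C(C)=C/C(=O)CO[Si](C)(C)C(C)(C)C | intermediate
9 | (2R,3E)-1-[(tert-butyldimethylsilyl)oxy]-4,8-dimethylnona-3,7-dien-2-ol | CC(C)=CCC/C(C)=C/[C@@H](O)CO[Si](C)(C)C(C)(C)C | intermediate
10 | triethyl orthoacetate | CC(OCC)(OCC)OCC | starting material
11 | ethyl (3S,4E)-6-[(tert-butyldimethylsilyl)oxy]-3-methyl-3-(4-methylpent-3-en-1-yl)hex-4-enoate | CC(C)=CCC[C@@](C)(CC(=O)OCC)/C=C/CO[Si](C)(C)C(C)(C)C | intermediate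
12 | ethyl (3S,4E)-6-hydroxy-3-methyl-3-(4-methylpent-3-en-1-yl)hex-4-enoate | CC(C)=CCC[C@@](C)(CC(=O)OCC)/C=C/CO | intermediate
13 | ethyl (3S,4E)-3-methyl-3-(4-methylpent-3-en-1-yl)-6-oxohex-4-enoate | CC(C)=CCC[C@@](C)(CC(=O)OCC)/C=C/C=O | intermediate
14 | methyl propiolate | C#CC(=O)OC | starting material
15 | 9-ethyl 1-methyl (4S,5E,7S)-4-hydroxy-7-methyl-7-(4-methylpent-3-en-1-yl)non-5-en-2-ynedioate | CC(C)=CCC[C@@](C)(CC(=O)OCC)/C=C/[C@H](O)C#CC(=O)OC | intermediate
16 | 9-ethyl 1-methyl (4S,5E,7S)-4-[(tert-butyldimethylsilyl)oxy]-7-methyl-7-(4-methylpent-3-en-1-yl)non-5-en-2-ynedioate | CC(C)=CCC[C@@](C)(CC(=O)OCC)/C=C/[C@H](O[Si](C)(C)C(C)(C)C)C#CC(=O)OC | intermediate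
17 | 9-ethyl 1-methyl (2Z,4S,5E,7S)-4-[(tert-butyldimethylsilyl)oxy]-3,7-dimethyl-7-(4-methylpent-3-en-1-yl)nona-2,5-dienedioate | CC(C)=CCC[C@@](C)(CC(=O)OCC)/C=C/[C@H](O[Si](C)(C)C(C)(C)C)/C(C)=C\C(=O)OC | intermediate
18 | (2Z,4S,5E,7S)-4-[(tert-butyldimethylsilyl)oxy]-3,7-dimethyl-7-(4-methylpent-3-en-1-yl)nona-2,5-diene-1,9-diol | CC(C)=CCC[C@@](C)(CCO)/C=C/[C@H](O[Si](C)(C)C(C)(C)C)/C(C)=C\CO | intermediate
19 | (3S,4E,6S,7Z)-9-bromo-6-[(tert-butyldimethylsilyl)oxy]-3,7-dimethyl-3-(4-methylpent-3-en-1-yl)nona-4,7-dien-1-ol | CC(C)=CCC[C@@](C)(CCO)/C=C/[C@H](O[Si](C)(C)C(C)(C)C)/C(C)=C\CBr | intermediate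
20 | (3S,4E,6S,7Z)-6-[(tert-butyldimethylsilyl)oxy]-3,7-dimethyl-3-(4-methylpent-3-en-1-yl)-9-(phenylsulfonyl)nona-4,7-dien-1-ol | CC(C)=CCC[C@@](C)(CCO)/C=C/[C@H](O[Si](C)(C)C(C)(C)C)/C(C)=C\CS(=O)(=O)c1ccccc1 | intermediate
21 | (3S,4E,6S,7Z)-6-[(tert-butyldimethylsilyl)oxy]-3,7-dimethyl-3-(4-methylpent-3-en-1-yl)-9-(phenylsulfonyl)nona-4,7-dienal | CC(C)=CCC[C@@](C)(CC=O)/C=C/[C@H](O[Si](C)(C)C(C)(C)C)/C(C)=C\CS(=O)(=O)c1ccccc1 | intermediate
22 | methyl acrylate | C=CC(=O)OC | starting material
23 | methyl (5S,6E,8S,9Z)-8-[(tert-butyldimethylsilyl)oxy]-3-hydroxy-5,9-dimethyl-2-methylidene-5-(4-methylpent-3-en-1-yl)-11-(phenylsulfonyl)undeca-6,9-dienoate (both C3 epimers) | CC(C)=CCC[C@@](C)(CC(O)C(=C)C(=O)OC)/C=C/[C@H](O[Si](C)(C)C(C)(C)C)/C(C)=C\CS(=O)(=O)c1ccccc1 | intermediate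
24 | methyl (5S,6E,8S,9Z)-3-acetoxy-8-[(tert-butyldimethylsilyl)oxy]-5,9-dimethyl-2-methylidene-5-(4-methylpent-3-en-1-yl)-11-(phenylsulfonyl)undeca-6,9-dienoate (both C3 epimers) | CC(C)=CCC[C@@](C)(CC(OC(C)=O)C(=C)C(=O)OC)/C=C/[C@H](O[Si](C)(C)C(C)(C)C)/C(C)=C\CS(=O)(=O)c1ccccc1 | intermediate
25 | methyl (1E,4S,5E,7S,8Z)-7-[(tert-butyldimethylsilyl)oxy]-4,8-dimethyl-4-(4-methylpent-3-en-1-yl)-10-(phenylsulfonyl)cycloundeca-1,5,8-triene-1-carboxylate (both C10 epimers) | CC(C)=CCC[C@]1(C)/C=C/[C@H](O[Si](C)(C)C(C)(C)C)/C(C)=C\C(S(=O)(=O)c2ccccc2)C/C(C(=O)OC)=C\C1 | intermediate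
26 | [(1E,4S,5E,7S,8Z)-7-[(tert-butyldimethylsilyl)oxy]-4,8-dimethyl-4-(4-methylpent-3-en-1-yl)-10-(phenylsulfonyl)cycloundeca-1,5,8-trien-1-yl]methanol (both C10 epimers) | CC(C)=CCC[C@]1(C)/C=C/[C@H](O[Si](C)(C)C(C)(C)C)/C(C)=C\C(S(=O)(=O)c2ccccc2)C/C(CO)=C\C1 | intermediate
27 | [(1E,4S,5E,7S,8Z)-7-[(tert-butyldimethylsilyl)oxy]-4,8-dimethyl-4-(4-methylpent-3-en-1-yl)cycloundeca-1,5,8-trien-1-yl]methanol | CC(C)=CCC[C@]1(C)/C=C/[C@H](O[Si](C)(C)C(C)(C)C)/C(C)=C\CC/C(CO)=C\C1 | intermediate
28 | tert-butyl{[(1S,2Z,6E,9S,10E)-6-{[(4-methoxybenzyl)oxy]methyl}-2,9-dimethyl-9-(4-methylpent-3-en-1-yl)cycloundeca-2,6,10-trien-1-yl]oxy}dimethylsilane | CC(C)=CCC[C@]1(C)/C=C/[C@H](O[Si](C)(C)C(C)(C)C)/C(C)=C\CC/C(COCc2ccc(OC)cc2)=C\C1 | intermediate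
29 | (1S,2Z,6E,9S,10E)-6-{[(4-methoxybenzyl)oxy]methyl}-2,9-dimethyl-9-(4-methylpent-3-en-1-yl)cycloundeca-2,6,10-trien-1-ol | CC(C)=CCC[C@]1(C)/C=C/[C@H](O)/C(C)=C\CC/C(COCc2ccc(OC)cc2)=C\C1 | intermediate
30 | (1S,2S,3E,5S,7E,11R)-8-{[(4-methoxybenzyl)oxy]methyl}-1,5-dimethyl-5-(4-methylpent-3-en-1-yl)-12-oxabicyclo[9.1.0]dodeca-3,7-dien-2-ol | CC(C)=CCC[C@]1(C)/C=C/[C@H](O)[C@]2(C)O[C@@H]2CC/C(COCc3ccc(OC)cc3)=C\C1 | intermediate
31 | 3-methylbut-2-enoic acid | CC(C)=CC(=O)O | starting material
32 | (1R,2S,3E,5S,7E,11R)-8-{[(4-methoxybenzyl)oxy]methyl}-1,5-dimethyl-5-(4-methylpent-3-en-1-yl)-12-oxabicyclo[9.1.0]dodeca-3,7-dien-2-yl 3-methylbut-2-enoate | CC(C)=CCC[C@]1(C)/C=C/[C@H](OC(=O)C=C(C)C)[C@]2(C)O[C@@H]2CC/C(COCc3ccc(OC)cc3)=C\C1 | intermediate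
33 | (1R,2S,3E,5S,7E,11R)-8-(hydroxymethyl)-1,5-dimethyl-5-(4-methylpent-3-en-1-yl)-12-oxabicyclo[9.1.0]dodeca-3,7-dien-2-yl 3-methylbut-2-enoate | CC(C)=CCC[C@]1(C)/C=C/[C@H](OC(=O)C=C(C)C)[C@]2(C)O[C@@H]2CC/C(CO)=C\C1 | target

**Totals**
Total step count: 23. Longest linear sequence: 23 steps (the route is fully linear from 1).

**Steps most likely to fail**

Step 16 (proposed new method). The ring closure may lose to intermolecular Michael addition (oligomerisation). The allyl anion may also shed silanolate by 1,4-elimination before it cyclises, or a second deprotonation of the product may expel sulfinate. The fallback uses only known chemistry and sets out from 23. The Baylis–Hillman alcohol would be converted with N-bromosuccinimide/(CH3)2S (SN2′ bromination) into the primary allylic bromide methyl (2Z,5S,6E,8S,9Z)-2-(bromomethyl)-8-[(tert-butyldimethylsilyl)oxy]-5,9-dimethyl-5-(4-methylpent-3-en-1-yl)-11-(phenylsulfonyl)undeca-2,6,9-trienoate F1, in which the trisubstituted enoate is already in place. F1 would then be cyclised by the classical intramolecular SN2 alkylation of the sulfone-stabilised allyl carbanion with an allylic bromide (KN(Si(CH3)3)2, THF, −78 °C, high dilution), the reaction type established for medium and large 1,5-diene carbocycles. This comes back to the route at 25.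

Step 21. Oxygen delivery may occur from a minor ring conformer and give poor facial selectivity. The disubstituted C3=C4 olefin, also allylic to the hydroxyl, may compete, or the doubly allylic alcohol may be over-oxidised to the dienone. The fallback sets out from 29 and replaces substrate direction by reagent control: Sharpless asymmetric epoxidation with Ti(O-i-Pr)4, L-(+)-diisopropyl tartrate and t-BuOOH over 4 Å molecular sieves in CH2Cl2 at −20 °C. For the (S) carbinol this tartrate is the matched partner and delivers oxygen to the face that gives the erythro (cis) epoxy alcohol. It makes no new compound (F0) and comes back at 30.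

Step 18. Hydride may be delivered to the wrong allyl terminus, or the Z olefin may isomerise through the π-allyl palladium intermediate. The fallback sets out from 26 and changes the mechanism to single-electron reductive desulfonylation with sodium amalgam, Na(Hg), buffered with Na2HPO4 in MeOH/THF at −20 °C. This avoids any allyl–metal intermediate, makes no new compound (F0) and comes back at 27.

**Further compounds**
F1 | step 16 | methyl (2Z,5S,6E,8S,9Z)-2-(bromomethyl)-8-[(tert-butyldimethylsilyl)oxy]-5,9-dimethyl-5-(4-methylpent-3-en-1-yl)-11-(phenylsulfonyl)undeca-2,6,9-trienoate | CC(C)=CCC[C@@](C)(C/C=C(\CBr)C(=O)OC)/C=C/[C@H](O[Si](C)(C)C(C)(C)C)/C(C)=C\CS(=O)(=O)c1ccccc1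
F0 | step 18 | none | none
F0 | step 21 | none | none
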